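The cyclopentane (ring A) is closed by a Nazarov 4π-electrocyclisation that joins the vinyl CH2 (C1) to the methyl-bearing carbon C8a of a cycloheptenyl vinyl ketone. In one operation a chiral Brønsted acid turns this monocycle into the hydroazulenone with the quaternary stereocentre set. The step exploits three features: the C3 oxygen of ring A (the dienone carbonyl), the C3a–C8a ring-fusion bond (the tetrasubstituted alkene), and the C4 oxygen of cycloheptene ring B, whose carbon loses the terminating proton, leaving a C3a=C4 enone for later oxygenation. The precursor comes from 4-methylcyclohexanone by one-carbon ring expansion.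

Key step: step 5

Remarks on the chemistry:
- Atom labels follow azulene numbering of the target (ring A: C1, C2, C3, C3a, C8a; ring B: C3a, C4, C5, C6, C7, C8, C8a).
- Compounds 3–7 are racemic at the methyl-bearing ring carbon (the future C6). This centre is remote from the reacting sites, gives 8 as a pair of C6 epimers, and becomes sp2 in step 6.
- Which antipode of the acid catalyst delivers 8aS is assumed to be settled by a test cyclisation.

Step 1
Reactants: 1 4-methylcyclohexanone; 2 ethyl diazoacetate
Product: 3 ethyl 5-methyl-2-oxocycloheptane-1-carboxylate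
Conditions: BF3·OEt2, Et2O, 0 °C → rt
Reagents that add atoms: none
Why: Lewis-acid-promoted diazoacetate homologation of a ketone (Tiffeneau–Demjanov-type ring expansion with loss of N2) should give a single constitutional isomer because the ketone is symmetric, placing the ester on the future C3a, the ketone on the future C8a and the methyl on the future C6.

Step 2
Reactants: 3 ethyl 5-methyl-2-oxocycloheptane-1-carboxylate
Product: 4 ethyl 5-methyl-2-[(trifluoromethanesulfonyl)oxy]cyclohept-1-ene-1-carboxylate
Conditions: NaH, Et2O, 0 °C; then Tf2O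
Reagents that add atoms: trifluoromethanesulfonic anhydride O=S(=O)(OS(=O)(=O)C(F)(F)F)C(F)(F)F
Why: O-sulfonylation of the sodium enolate of a β-keto ester should give the tetrasubstituted enol triflate regiospecifically between the two carbonyl carbons.

Step 3
Reactants: 4 ethyl 5-methyl-2-[(trifluoromethanesulfonyl)oxy]cyclohept-1-ene-1-carboxylate
Product: 5 ethyl 2,5-dimethylcyclohept-1-ene-1-carboxylate
Conditions: MeMgBr, Fe(acac)3 (5 mol %), THF/NMP, −30 °C
Reagents that add atoms: methylmagnesium bromide C[Mg]Br
Why: Iron-catalysed Kumada-type cross-coupling of an enol triflate with a methyl Grignard reagent should outpace attack on the ester at low temperature and installs the future C8a methyl on the tetrasubstituted alkene.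

Step 4
Reactants: 5 ethyl 2,5-dimethylcyclohept-1-ene-1-carboxylate
Product: 7 1-(2,5-dimethylcyclohept-1-en-1-yl)prop-2-en-1-one, via Weinreb amide 6 (not isolated)
Conditions: MeNH(OMe)·HCl, iPrMgCl, THF, −20 → 0 °C; then CH2=CHMgBr, 0 °C; inverse quench into cold 1 M HCl; product stored cold with BHT
Reagents that add atoms: vinylmagnesium bromide C=C[Mg]Br; N,O-dimethylhydroxylamine hydrochloride CNOC.Cl (its atoms stay only in 6)
Why: One-pot Weinreb ketone synthesis, in which the magnesium amide converts the ester into the N-methoxy-N-methylamide and its chelated tetrahedral adduct with the vinyl Grignard reagent resists over-addition, while the acidic quench protonates the liberated amine so that it cannot add to the vinyl ketone.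

Step 5
Reactants: 7 1-(2,5-dimethylcyclohept-1-en-1-yl)prop-2-en-1-one
Product: 8 (8aS)-6,8a-dimethyl-2,5,6,7,8,8a-hexahydroazulen-3(1H)-one (both C6 epimers)
Conditions: chiral BINOL-derived imidodiphosphorimidate (IDPi) Brønsted acid (5 mol %), toluene, −20 °C → rt
Reagents that add atoms: none
Why: Proposed new method: the confined chiral acid protonates the carbonyl of 7 to a 3-hydroxypentadienyl cation paired with the chiral anion, conrotatory 4π-electrocyclisation bonds the vinyl CH2 (C1) to the methyl-bearing C8a, and the hydroxyallyl cation ends by loss of a C4 proton and tautomerisation to the C3a=C4 enone. The closest known reaction types are the imidodiphosphorimidate-catalysed asymmetric Nazarov cyclisation of simple acyclic divinyl ketones and the achiral acid-promoted Nazarov closure of 2-alkylcycloalkenyl vinyl ketones to angularly alkylated bicyclic enones; new is catalyst control at a terminus that becomes an all-carbon quaternary centre opposite an unsubstituted vinyl group. Ring A is closed in the 4π-conrotatory (formally 5-endo) mode of a pentadienyl cation. C8a is the only new stereocentre that is kept, and its configuration follows from the sense of conrotation (torquoselectivity) imposed by the chiral counter-anion, the racemic C6 centre being remote. The step needs enantiofacial control at a terminus whose two faces differ only as methyl versus ring CH2, which the confined anion pocket has to provide, and it needs termination at C4 instead of a 1,2-methyl shift or proton loss from C1, which the available C4 hydrogens and the greater stability of the more substituted conjugated C3a=C4 enone should secure under the equilibrating acidic conditions.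

Step 6
Reactants: 8 (8aS)-6,8a-dimethyl-2,5,6,7,8,8a-hexahydroazulen-3(1H)-one
Product: 9 (8aS)-6,8a-dimethyl-2,7,8,8a-tetrahydroazulen-3(1H)-one
Conditions: chloranil (1.2 equiv), t-BuOH, reflux
Reagents that add atoms: none
Why: Quinone dehydrogenation of an enone to the linear dienone (hydride abstraction from the tertiary C6–H of the extended dienol, the chloranil conversion of 4-en-3-ones into 4,6-dien-3-ones) should make both C6 epimers converge on one compound, and the quaternary C8a cannot epimerise.

Step 7
Reactants: 9 (8aS)-6,8a-dimethyl-2,7,8,8a-tetrahydroazulen-3(1H)-one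
Product: 10 (3aR,4S,8aS)-3a,4-epoxy-6,8a-dimethyl-2,3a,4,7,8,8a-hexahydroazulen-3(1H)-one
Conditions: 30% aq. H2O2, NaOH (cat.), MeOH, 0 °C
Reagents that add atoms: hydrogen peroxide OO
Why: Weitz–Scheffer nucleophilic epoxidation should take the α,β-alkene of the dienone (hydroperoxide adds to the unhindered C4, the δ-carbon being disubstituted), and closure of the peroxy enolate at C3a is expected on the face anti to the adjacent 8a-methyl, which sets C3a and C4 relative to C8a.

Step 8
Reactants: 10 (3aR,4S,8aS)-3a,4-epoxy-6,8a-dimethyl-2,3a,4,7,8,8a-hexahydroazulen-3(1H)-one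
Product: 11 (3aS,4S,8aS)-4-hydroxy-6,8a-dimethyl-2,3a,4,7,8,8a-hexahydroazulen-3(1H)-one
Conditions: SmI2 (2.2 equiv), THF/MeOH, −90 °C; used directly
Reagents that add atoms: none
Why: Samarium diiodide reduction of an α,β-epoxy ketone cleaves the Cα–O bond through the ketyl and keeps the C4–O bond, and kinetic protonation of the samarium enolate at C3a by methanol (plausibly bound to the C4 alkoxide) from the face anti to the angular methyl should give the trans ring fusion with H-3a and the C4 hydroxyl cis.

Step 9
Reactants: 11 (3aS,4S,8aS)-4-hydroxy-6,8a-dimethyl-2,3a,4,7,8,8a-hexahydroazulen-3(1H)-one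
Product: 12 (3R,3aS,4S,8aS)-6,8a-dimethyl-3-(propan-2-yl)-1,2,3,3a,4,7,8,8a-octahydroazulene-3,4-diol
Conditions: iPrMgCl (3 equiv), LaCl3·2LiCl, THF, −20 °C; aq. NH4Cl
Reagents that add atoms: isopropylmagnesium chloride CC(C)[Mg]Cl
Why: Lanthanum-promoted Grignard 1,2-addition to a hindered enolisable cyclopentanone (the first equivalent forms the C4 alkoxide) should occur on the face of H-3a, anti to the 1,3-related angular methyl as in additions to 15-oxo steroids and assisted by chelation through the C4 alkoxide, so the new C3 hydroxyl ends cis to the 8a-methyl.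

Step 10
Reactants: 12 (3R,3aS,4S,8aS)-6,8a-dimethyl-3-(propan-2-yl)-1,2,3,3a,4,7,8,8a-octahydroazulene-3,4-diol; 13 4-acetoxybenzoyl chloride
Product: 14 (3R,3aS,4S,8aS)-3-hydroxy-6,8a-dimethyl-3-(propan-2-yl)-1,2,3,3a,4,7,8,8a-octahydroazulen-4-yl 4-acetoxybenzoate
Conditions: pyridine, DMAP (cat.), CH2Cl2, 0 °C → rt
Reagents that add atoms: none
Why: DMAP-catalysed acylation should discriminate the secondary allylic alcohol from the hindered tertiary one, and the phenol is masked as its acetate so that the acid chloride cannot self-condense.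

Step 11
Reactants: 14 (3R,3aS,4S,8aS)-3-hydroxy-6,8a-dimethyl-3-(propan-2-yl)-1,2,3,3a,4,7,8,8a-octahydroazulen-4-yl 4-acetoxybenzoate
Product: 15 (3R,3aS,4S,8aS)-3-hydroxy-6,8a-dimethyl-3-(propan-2-yl)-1,2,3,3a,4,7,8,8a-octahydroazulen-4-yl 4-hydroxybenzoate
Conditions: pyrrolidine, CH2Cl2, 0 °C
Reagents that add atoms: none
Why: Aminolysis of the aryl acetate by pyrrolidine should be far faster than attack on the hindered alkyl benzoate because phenoxide is the better leaving group, and no stereocentre is touched.

Compound list
1 | 4-methylcyclohexanone | CC1CCC(=O)CC1 | starting material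
2 | ethyl diazoacetate | CCOC(=O)C=[N+]=[N-] | starting material
3 | ethyl 5-methyl-2-oxocycloheptane-1-carboxylate (racemic, keto/enol and diastereomer mixture) | CCOC(=O)C1CCC(C)CCC1=O | intermediate
4 | ethyl 5-methyl-2-[(trifluoromethanesulfonyl)oxy]cyclohept-1-ene-1-carboxylate (racemic) | CCOC(=O)C1=C(OS(=O)(=O)C(F)(F)F)CCC(C)CC1 | intermediate
5 | ethyl 2,5-dimethylcyclohept-1-ene-1-carboxylate (racemic) | CCOC(=O)C1=C(C)CCC(C)CC1 | intermediate
6 | N-methoxy-N,2,5-trimethylcyclohept-1-ene-1-carboxamide (racemic, Weinreb amide) | CON(C)C(=O)C1=C(C)CCC(C)CC1 | intermediate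
7 | 1-(2,5-dimethylcyclohept-1-en-1-yl)prop-2-en-1-one (racemic) | C=CC(=O)C1=C(C)CCC(C)CC1 | intermediate
8 | (8aS)-6,8a-dimethyl-2,5,6,7,8,8a-hexahydroazulen-3(1H)-one (both C6 epimers) | CC1CC[C@@]2(C)CCC(=O)C2=CC1 | intermediate
9 | (8aS)-6,8a-dimethyl-2,7,8,8a-tetrahydroazulen-3(1H)-one | CC1=CC=C2C(=O)CC[C@]2(C)CC1 | intermediate
10 | (3aR,4S,8aS)-3a,4-epoxy-6,8a-dimethyl-2,3a,4,7,8,8a-hexahydroazulen-3(1H)-one (epoxide oxygen anti to the 8a-methyl) | CC1=C[C@@H]2O[C@@]23C(=O)CC[C@]3(C)CC1 | intermediate
11 | (3aS,4S,8aS)-4-hydroxy-6,8a-dimethyl-2,3a,4,7,8,8a-hexahydroazulen-3(1H)-one (trans-fused) | CC1=C[C@H](O)[C@@H]2[C@@](C)(CC1)CCC2=O | intermediate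
12 | (3R,3aS,4S,8aS)-6,8a-dimethyl-3-(propan-2-yl)-1,2,3,3a,4,7,8,8a-octahydroazulene-3,4-diol | CC1=C[C@H](O)[C@@H]2[C@@](C)(CC1)CC[C@@]2(O)C(C)C | intermediate
13 | 4-acetoxybenzoyl chloride | CC(=O)Oc1ccc(cc1)C(Cl)=O | starting material
14 | (3R,3aS,4S,8aS)-3-hydroxy-6,8a-dimethyl-3-(propan-2-yl)-1,2,3,3a,4,7,8,8a-octahydroazulen-4-yl 4-acetoxybenzoate | CC1=C[C@H](OC(=O)c2ccc(OC(C)=O)cc2)[C@@H]2[C@@](C)(CC1)CC[C@@]2(O)C(C)C | intermediate
15 | (3R,3aS,4S,8aS)-3-hydroxy-6,8a-dimethyl-3-(propan-2-yl)-1,2,3,3a,4,7,8,8a-octahydroazulen-4-yl 4-hydroxybenzoate | CC1=C[C@H](OC(=O)c2ccc(O)cc2)[C@@H]2[C@@](C)(CC1)CC[C@@]2(O)C(C)C | target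

Total step count: 11. Longest linear sequence: 11 steps (from 1 to 15).

Steps most likely to fail

Step 5 (Proposed new method). The risks are insufficient torquoselectivity at a terminus whose faces differ only as methyl versus ring CH2, acid-induced oligomerisation of the unsubstituted vinyl ketone before cyclisation, and a 1,2-methyl shift of the hydroxyallyl cation. The fallback uses known chemistry and sets out from 7. Cyclisation with an achiral strong acid (MeSO3H/P2O5, CH2Cl2, 0 °C → rt, the classical Nazarov closure of 2-alkylcycloalkenyl vinyl ketones) gives racemic 6,8a-dimethyl-2,5,6,7,8,8a-hexahydroazulen-3(1H)-one F1. Dehydrogenation with chloranil as in step 6 gives racemic 6,8a-dimethyl-2,7,8,8a-tetrahydroazulen-3(1H)-one F2. The enantiomers of this single-stereocentre, strongly UV-absorbing dienone are separated by preparative chromatography on a chiral stationary phase; the (8aS)-enantiomer is 9, where the route is rejoined.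

Step 7. The risk is closure of the peroxy enolate on the face syn to the angular methyl (poor or reversed facial selectivity), or competing 1,6-attack of hydroperoxide, either of which would spoil the C3a/C4 configuration relative to C8a. The fallback fixes C4 by hydroxyl-directed reduction instead of by epoxidation and sets out from 9. The epoxide formed on the methyl face, (3aS,4R,8aS)-3a,4-epoxy-6,8a-dimethyl-2,3a,4,7,8,8a-hexahydroazulen-3(1H)-one F3, is carried through the conditions of steps 8 and 9. This gives the 4-epimeric aldol (3aS,4R,8aS)-4-hydroxy-6,8a-dimethyl-2,3a,4,7,8,8a-hexahydroazulen-3(1H)-one F4 and then the diol (3R,3aS,4R,8aS)-6,8a-dimethyl-3-(propan-2-yl)-1,2,3,3a,4,7,8,8a-octahydroazulene-3,4-diol F5. MnO2 oxidises only the allylic secondary alcohol to the β-hydroxy enone (3R,3aR,8aS)-3-hydroxy-6,8a-dimethyl-3-(propan-2-yl)-2,3,3a,7,8,8a-hexahydroazulen-4(1H)-one F6. Me4NBH(OAc)3 in MeCN/AcOH then delivers hydride from the tertiary hydroxyl (Evans–Saksena anti reduction) to give 12, where the route is rejoined.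

Step 9. The risks are enolisation and β-hydride reduction competing with addition of the branched Grignard reagent, elimination of the β-alkoxide back to the dienone, and insufficient facial bias at C3. The fallback sets out from 11. Isopropenylmagnesium bromide with CeCl3 (an sp2 nucleophile that cannot transfer a β-hydride and is less basic) gives (3S,3aS,4S,8aS)-6,8a-dimethyl-3-(prop-1-en-2-yl)-1,2,3,3a,4,7,8,8a-octahydroazulene-3,4-diol F7. Hydrogenation of only its 1,1-disubstituted alkene with H2 and RhCl(PPh3)3 leaves the trisubstituted ring alkene untouched and gives 12, where the route is rejoined.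

Further compounds
F1 | step 5 | racemic 6,8a-dimethyl-2,5,6,7,8,8a-hexahydroazulen-3(1H)-one | CC1CCC2(C)CCC(=O)C2=CC1
F2 | step 5 | racemic 6,8a-dimethyl-2,7,8,8a-tetrahydroazulen-3(1H)-one | CC1=CC=C2C(=O)CCC2(C)CC1
F3 | step 7 | (3aS,4R,8aS)-3a,4-epoxy-6,8a-dimethyl-2,3a,4,7,8,8a-hexahydroazulen-3(1H)-one | CC1=C[C@H]2O[C@]23C(=O)CC[C@]3(C)CC1
F4 | step 7 | (3aS,4R,8aS)-4-hydroxy-6,8a-dimethyl-2,3a,4,7,8,8a-hexahydroazulen-3(1H)-one | CC1=C[C@@H](O)[C@@H]2[C@@](C)(CC1)CCC2=O
F5 | step 7 | (3R,3aS,4R,8aS)-6,8a-dimethyl-3-(propan-2-yl)-1,2,3,3a,4,7,8,8a-octahydroazulene-3,4-diol | CC1=C[C@@H](O)[C@@H]2[C@@](C)(CC1)CC[C@@]2(O)C(C)C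
F6 | step 7 | (3R,3aR,8aS)-3-hydroxy-6,8a-dimethyl-3-(propan-2-yl)-2,3,3a,7,8,8a-hexahydroazulen-4(1H)-one | CC1=CC(=O)[C@@H]2[C@@](C)(CC1)CC[C@@]2(O)C(C)C
F7 | step 9 | (3S,3aS,4S,8aS)-6,8a-dimethyl-3-(prop-1-en-2-yl)-1,2,3,3a,4,7,8,8a-octahydroazulene-3,4-diol | CC1=C[C@H](O)[C@@H]2[C@@](C)(CC1)CC[C@@]2(O)C(C)=C
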